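**Retrosynthetic overview**
- Feature: the cyclohexene ring is a masked 2-pyrone-5-carboxylate joined to a cis-dioxy alkene. Ring carbons C1–C4 with C7 come from the pyrone (its carbonyl carbon sits on C1, its ring oxygen on C4, its ester carbon is C7); C5–C6 come from the alkene.
- Late disconnections: the C5 benzoate from the cis-5,6-diol through a cyclic orthobenzoate; the C1 acetate from a C1 carboxylic acid by anodic (Hofer–Moest) decarboxylation; the C7 benzoate from the ester by reduction and benzoylation; the C1 acid and C4 hydroxyl from the bridging lactone.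
- Key disconnection: bonds C4–C5 and C1–C6, made together in a catalytic enantioselective inverse-demand Diels–Alder reaction of methyl coumalate with 2,2-dimethyl-1,3-dioxole, the CO2 bridge being kept. This is the only ring-forming step (the carbocycle); the dioxolane ring is carried in and later removed, the lactone ring is opened.
- The dioxole is made from 2,2-dimethyl-1,3-dioxolane by radical chlorination and dehydrochlorination.

Key step: step 3

Remark: the target locants C1 (OAc), C2, C3 (bearing C7), C4 (OH), C5 (OBz), C6 (OH) are used for all cyclohexene intermediates; O4, O5, O6 are the oxygens on those carbons; α is the face of the C1 and C4 oxygens, β the face of O5 and O6.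

Step 1
Reactants: 1 2,2-dimethyl-1,3-dioxolane
Product: 2 4-chloro-2,2-dimethyl-1,3-dioxolane (racemic)
Conditions: SO2Cl2 (0.9 equiv), AIBN (cat.), neat, 60–70 °C, N2 sweep; distilled
Reagents that add atoms: sulfuryl chloride, O=S(=O)(Cl)Cl
Why: Radical-chain chlorination attacks the only C–H bonds α to oxygen (the four equivalent ring hydrogens), as in the α-chlorination of tetrahydrofuran, 1,4-dioxane and ethylene carbonate, and the gas sweep removes HCl before it can open the ketal.

Step 2
Reactants: 2 4-chloro-2,2-dimethyl-1,3-dioxolane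
Product: 3 2,2-dimethyl-1,3-dioxole
Conditions: n-Bu3N (1.3 equiv), 110–130 °C, product distilled out as it forms
Reagents that add atoms: none
Why: α-Chloro ethers lose HCl on heating with a tertiary amine (the dehydrochlorination that turns chloroethylene carbonate into vinylene carbonate), and distilling the volatile enol ether away from the amine salt protects it from acid.

Step 3
Reactants: 3 2,2-dimethyl-1,3-dioxole; 4 methyl coumalate (methyl 2-oxo-2H-pyran-5-carboxylate)
Product: 5 methyl (1S,4R,7S,8S)-7,8-(isopropylidenedioxy)-3-oxo-2-oxabicyclo[2.2.2]oct-5-ene-6-carboxylate (endo adduct; acetonide oxygens anti to the lactone bridge)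
Conditions: (S)-3,3-diphenyl-1-(2-methylphenyl)tetrahydro-1H,3H-pyrrolo[1,2-c][1,3,2]oxazaborole (20 mol %), AlBr3 (16 mol %), 3 (2 equiv), CH2Cl2, −78 → −40 °C; Et3N quench at −40 °C
Reagents that add atoms: none
Why: Proposed new method: the AlBr3-activated oxazaborolidine binds the pyrone carbonyl oxygen of 4 through the lone pair anti to the ring oxygen, supported by a C–H···O contact of the adjacent pyrone C3–H (a chelate of the kind used in lanthanide–binaphthol catalysis of 3-carboalkoxy-2-pyrones cannot form because the two carbonyls of 4 lie across the ring), and the lowered diene LUMO takes up the dioxole HOMO in a concerted, asynchronous, suprafacial inverse-demand [4+2] in which bond C4–C5 (at pyrone C6) leads and bond C1–C6 (at pyrone C3) follows. The closest known reaction types are Lewis-acid-catalysed inverse-demand Diels–Alder additions of enol ethers to 2-pyrone esters with the CO2 bridge kept, and enantioselective cycloadditions of enol ethers to acrylates and quinones under the same oxazaborolidine–AlBr3 catalyst with the same single-carbonyl binding. The cyclohexene ring is closed by this intermolecular [4+2] annulation, both ring bonds being made in one step, while the lactone and dioxolane rings are carried in from 4 and 3, which gives the lactone-bridged bicyclo[2.2.2]octene. C5 and C6 are cis because the ring alkene adds suprafacially, C1 and C4 are tied to one face by the lactone bridge, O5 and O6 come out anti to that bridge through the endo approach, and the absolute sense (addition to the pyrone face that is Re at pyrone C6 and Si at pyrone C3) is fixed by the catalyst, whose aryl group covers the opposite face. The step needs endo selectivity, facial selectivity and retention of CO2: endo is secured by the substrates, since the exo approach would push the dioxole oxygens against the ring oxygen and carbonyl oxygen of the pyrone whereas endo sets them under the electron-poor pyrone C4–C5 unit, and CO2 is kept because the adduct stays below 0 °C until the catalyst is quenched. The (S)-catalyst is written from the α-C–H···O binding model, and the (R)-catalyst would be taken if the first run showed the opposite sense.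

Step 4
Reactants: 5 endo adduct
Product: 7 (1R,4S,5R,6S)-4-hydroxy-5,6-(isopropylidenedioxy)-3-(methoxycarbonyl)cyclohex-2-ene-1-carboxylic acid, via lithium carboxylate 6 (not isolated)
Conditions: LiOH (1.1 equiv), THF/H2O (3:1), 0 °C; then 1 M HCl to pH 3–4, 0 °C
Reagents that add atoms: lithium hydroxide, [Li+].[OH-]
Why: Saponification, in which the strained bicyclo[2.2.2] lactone is cleaved by hydroxide much faster than the conjugated methyl ester, freeing the C1 carboxylate and the C4 hydroxyl without touching a stereocentre.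

Step 5
Reactants: 7 hydroxy acid
Product: 9 (1R,4S,5S,6S)-4-(tert-butyldimethylsilyloxy)-5,6-(isopropylidenedioxy)-3-(methoxycarbonyl)cyclohex-2-ene-1-carboxylic acid, via bis-silyl compound 8 (not isolated)
Conditions: TBSOTf (2.4 equiv), 2,6-lutidine (3 equiv), CH2Cl2, −78 → 0 °C; then AcOH/H2O/THF (3:1:1), rt, 1 h
Reagents that add atoms: tert-butyldimethylsilyl triflate, CC(C)(C)[Si](C)(C)OS(=O)(=O)C(F)(F)F
Why: Silylation of the hindered allylic C4 hydroxyl with the silyl triflate also gives the silyl ester, which brief aqueous acetic acid hydrolyses selectively while the secondary silyl ether and the acetonide stay.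

Step 6
Reactants: 9 silyl ether acid
Product: 10 (1R,4S,5S,6S)-4-(tert-butyldimethylsilyloxy)-3-(hydroxymethyl)-5,6-(isopropylidenedioxy)cyclohex-2-ene-1-carboxylic acid
Conditions: i-Bu2AlH (4.5 equiv), CH2Cl2, −78 °C; aq. potassium sodium tartrate, pH 4
Reagents that add atoms: none
Why: 1,2-Reduction of the conjugated methyl ester to the allylic alcohol by the aluminium hydride, the first equivalent turning the acid into an aluminium carboxylate that is not reduced at −78 °C.

Step 7
Reactants: 10 hydroxymethyl acid
Product: 12 (1R,4S,5S,6S)-3-(benzoyloxymethyl)-4-(tert-butyldimethylsilyloxy)-5,6-(isopropylidenedioxy)cyclohex-2-ene-1-carboxylic acid, via mixed anhydride 11 (not isolated)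
Conditions: BzCl (3 equiv), pyridine, CH2Cl2 (dilute), 0 °C; then H2O/pyridine, rt; work-up at pH 3–4
Reagents that add atoms: benzoyl chloride, O=C(Cl)c1ccccc1
Why: Acylation of the only free hydroxyl (primary, allylic) with excess benzoyl chloride, the carboxyl group passing through its mixed benzoic anhydride, which cannot lactonise (O4 is silylated and C7 is trans to C1 across the alkene) and is hydrolysed back to the acid by aqueous pyridine.

Step 8
Reactants: 12 benzoate acid
Product: 14 (1R,4S,5S,6S)-1-acetoxy-3-(benzoyloxymethyl)-4-(tert-butyldimethylsilyloxy)-5,6-(isopropylidenedioxy)cyclohex-2-ene (acetate on the α face), via allyl cation 13 (not isolated)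
Conditions: undivided cell, graphite anode, platinum cathode, KOAc (0.3 equiv), AcOH/CH2Cl2 (2:1), constant current (about 3 F/mol), 10–15 °C
Reagents that add atoms: acetic acid, CC(=O)O
Why: Hofer–Moest (non-Kolbe) oxidation, in which two-electron anodic oxidation of the β,γ-unsaturated carboxylate expels CO2 to give the C1–C2–C3 allyl cation, which acetic acid should capture at the less hindered secondary terminus C1 (restoring the trisubstituted C2=C3 alkene) from the α face, anti to the cis-fused acetonide that screens the β face at C6, so that the new C1 stereocentre is set trans to O6 by the substrate.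

Step 9
Reactants: 14 allylic acetate
Product: 15 (1R,4S,5R,6R)-1-acetoxy-3-(benzoyloxymethyl)cyclohex-2-ene-4,5,6-triol
Conditions: TFA/H2O (9:1), 0 °C → rt
Reagents that add atoms: none
Why: Acid hydrolysis removes the isopropylidene ketal and the silyl ether in one operation, while the allylic acetate and benzoate, whose ionisation is disfavoured by the flanking oxygen substituents, and all four stereocentres are left alone.

Step 10
Reactants: 15 triol
Product: 17 (1R,4S,5R,6S)-1-acetoxy-5-benzoyloxy-3-(benzoyloxymethyl)cyclohex-2-ene-4,6-diol (target), via cyclic orthobenzoate 16 (not isolated)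
Conditions: PhC(OMe)3 (1.5 equiv), camphorsulfonic acid (5 mol %), MeCN, rt; then AcOH/H2O (4:1), rt
Reagents that add atoms: trimethyl orthobenzoate, COC(OC)(OC)c1ccccc1; water, O
Why: Acid-catalysed exchange forms the cyclic orthobenzoate on the only cis-1,2-diol (O5/O6, since O4 is trans to O5), and its mild hydrolysis should open the ortho-acid intermediate to the axial ester and equatorial alcohol, that is benzoate on O5, because A(1,2) strain with the C3 substituent keeps O4 and with it O5 axial and O6 equatorial, as in the known one-pot orthoester acylation of cis-diols in sugar triols.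

**Compound list**
1 | 2,2-dimethyl-1,3-dioxolane | CC1(C)OCCO1 | starting material
2 | 4-chloro-2,2-dimethyl-1,3-dioxolane (racemic) | CC1(C)OCC(Cl)O1 | intermediate
3 | 2,2-dimethyl-1,3-dioxole | CC1(C)OC=CO1 | intermediate
4 | methyl coumalate | COC(=O)C1=COC(=O)C=C1 | starting material
5 | methyl (1S,4R,7S,8S)-7,8-(isopropylidenedioxy)-3-oxo-2-oxabicyclo[2.2.2]oct-5-ene-6-carboxylate (endo adduct) | O=C3[C@@H]1C=C(C(=O)OC)[C@H](O3)[C@H]2OC(C)(C)O[C@@H]12 | intermediate
6 | lithium salt of 7 | [Li+].[O-]C(=O)[C@@H]1C=C(C(=O)OC)[C@H](O)[C@H]2OC(C)(C)O[C@@H]12 | intermediate (not isolated)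
7 | (1R,4S,5R,6S)-4-hydroxy-5,6-(isopropylidenedioxy)-3-(methoxycarbonyl)cyclohex-2-ene-1-carboxylic acid | OC(=O)[C@@H]1C=C(C(=O)OC)[C@H](O)[C@H]2OC(C)(C)O[C@@H]12 | intermediate
8 | tert-butyldimethylsilyl ester of 9 | CC(C)(C)[Si](C)(C)OC(=O)[C@@H]1C=C(C(=O)OC)[C@H](O[Si](C)(C)C(C)(C)C)[C@H]2OC(C)(C)O[C@@H]12 | intermediate (not isolated)
9 | (1R,4S,5S,6S)-4-(tert-butyldimethylsilyloxy)-5,6-(isopropylidenedioxy)-3-(methoxycarbonyl)cyclohex-2-ene-1-carboxylic acid | OC(=O)[C@@H]1C=C(C(=O)OC)[C@H](O[Si](C)(C)C(C)(C)C)[C@H]2OC(C)(C)O[C@@H]12 | intermediate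
10 | (1R,4S,5S,6S)-4-(tert-butyldimethylsilyloxy)-3-(hydroxymethyl)-5,6-(isopropylidenedioxy)cyclohex-2-ene-1-carboxylic acid | OC(=O)[C@@H]1C=C(CO)[C@H](O[Si](C)(C)C(C)(C)C)[C@H]2OC(C)(C)O[C@@H]12 | intermediate
11 | mixed benzoic anhydride of 12 | O=C(OC(=O)c4ccccc4)[C@@H]1C=C(COC(=O)c3ccccc3)[C@H](O[Si](C)(C)C(C)(C)C)[C@H]2OC(C)(C)O[C@@H]12 | intermediate (not isolated)
12 | (1R,4S,5S,6S)-3-(benzoyloxymethyl)-4-(tert-butyldimethylsilyloxy)-5,6-(isopropylidenedioxy)cyclohex-2-ene-1-carboxylic acid | OC(=O)[C@@H]1C=C(COC(=O)c3ccccc3)[C@H](O[Si](C)(C)C(C)(C)C)[C@H]2OC(C)(C)O[C@@H]12 | intermediate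
13 | C1–C2–C3 allyl cation from 12 | [CH+]1C=C(COC(=O)c3ccccc3)[C@H](O[Si](C)(C)C(C)(C)C)[C@H]2OC(C)(C)O[C@@H]12 | intermediate (not isolated)
14 | (1R,4S,5S,6S)-1-acetoxy-3-(benzoyloxymethyl)-4-(tert-butyldimethylsilyloxy)-5,6-(isopropylidenedioxy)cyclohex-2-ene | CC(=O)O[C@@H]1C=C(COC(=O)c3ccccc3)[C@H](O[Si](C)(C)C(C)(C)C)[C@H]2OC(C)(C)O[C@@H]12 | intermediate
15 | (1R,4S,5R,6R)-1-acetoxy-3-(benzoyloxymethyl)cyclohex-2-ene-4,5,6-triol | CC(=O)O[C@@H]1C=C(COC(=O)c2ccccc2)[C@H](O)[C@@H](O)[C@H]1O | intermediate
16 | 5,6-O-(α-methoxybenzylidene) orthoester of 15 (epimers at the orthoester carbon) | CC(=O)O[C@@H]1C=C(COC(=O)c3ccccc3)[C@H](O)[C@H]2OC(OC)(c4ccccc4)O[C@@H]12 | intermediate (not isolated)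
17 | (1R,4S,5R,6S)-1-acetoxy-5-benzoyloxy-3-(benzoyloxymethyl)cyclohex-2-ene-4,6-diol (CNP0169028.1) | CC(=O)O[C@@H]1C=C(COC(=O)c2ccccc2)[C@H](O)[C@@H](OC(=O)c2ccccc2)[C@H]1O | target

Total step count: 10. Longest linear sequence: 10 steps (1 → 17); methyl coumalate 4 enters at step 3.

**Steps most likely to fail**

Step 3 (Proposed new method). Facial selection by a catalyst that holds only one carbonyl may be poor, the strong Lewis acid may polymerise the dioxole, or exo approach may compete. Fallback with known chemistry, setting out from 3 and 4: the cycloaddition is run without chiral control (Yb(OTf)3, 5 mol %, CH2Cl2, 0 °C to rt, or neat at 50–60 °C), as is known for coumalate esters with enol ethers, to give the racemic endo adduct F1. Hydrolysis with LiOH as in step 4 gives the racemic hydroxy acid F2. Classical resolution by crystallisation with 1-phenylethylamine (whichever enantiomer crystallises the wanted acid) gives the diastereomerically pure ammonium salt F3, and acidification returns to the route at 7.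

Step 8. Acetate may add to the β face or to the C3 terminus, the cation may lose a proton to a diene, or radical coupling may compete at the anode. Fallback setting out from 12: the acid is converted with N-hydroxypyridine-2-thione and DCC into the thiohydroxamate (Barton) ester F4. Visible-light irradiation under O2 with t-BuSH gives the C1 hydroperoxide F5 as a mixture of epimers, and Ac2O/pyridine dehydrates both epimers to the single enone F6. Luche reduction (NaBH4, CeCl3·7H2O, MeOH, −78 °C) delivers hydride anti to the acetonide and should give the β-alcohol F7 (hydroxyl cis to O6). Mitsunobu reaction with acetic acid (PPh3, DIAD) inverts C1 and comes back to the route at 14.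

Step 10. The orthoester may open toward O6, or the benzoyl group may migrate between O5, O6 and O4 during hydrolysis, giving mixtures. Fallback setting out from 14: the ketal alone is hydrolysed (80 % aq. AcOH, 40 °C) with the hindered silyl ether kept, giving the 5,6-diol F8. Et3SiCl/imidazole at −20 °C silylates the less hindered equatorial O6 (O5 is flanked by the bulky O4 silyl ether) to give F9. BzCl/DMAP/pyridine then benzoylates the remaining O5 hydroxyl to give F10, and HF·pyridine removes both silyl groups, coming back at 17.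

**Further compounds**
F1 | step 3 | racemic endo adduct (5 and its enantiomer) | O=C3[C@@H]1C=C(C(=O)OC)[C@H](O3)[C@H]2OC(C)(C)O[C@@H]12.O=C3[C@H]1C=C(C(=O)OC)[C@@H](O3)[C@@H]2OC(C)(C)O[C@H]12
F2 | step 3 | racemic hydroxy acid (7 and its enantiomer) | OC(=O)[C@@H]1C=C(C(=O)OC)[C@H](O)[C@H]2OC(C)(C)O[C@@H]12.OC(=O)[C@H]1C=C(C(=O)OC)[C@@H](O)[C@@H]2OC(C)(C)O[C@H]12
F3 | step 3 | 1-phenylethylammonium salt of 7 (hand of the amine not drawn) | [O-]C(=O)[C@@H]1C=C(C(=O)OC)[C@H](O)[C@H]2OC(C)(C)O[C@@H]12.CC([NH3+])c1ccccc1
F4 | step 8 | 2-thioxopyridin-1(2H)-yl ester of 12 | S=C5C=CC=CN5OC(=O)[C@@H]1C=C(COC(=O)c3ccccc3)[C@H](O[Si](C)(C)C(C)(C)C)[C@H]2OC(C)(C)O[C@@H]12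
F5 | step 8 | 3-(benzoyloxymethyl)-4-(tert-butyldimethylsilyloxy)-1-hydroperoxy-5,6-(isopropylidenedioxy)cyclohex-2-ene (epimers at C1) | OOC1C=C(COC(=O)c3ccccc3)[C@H](O[Si](C)(C)C(C)(C)C)[C@H]2OC(C)(C)O[C@@H]12
F6 | step 8 | 3-(benzoyloxymethyl)-4-(tert-butyldimethylsilyloxy)-5,6-(isopropylidenedioxy)cyclohex-2-en-1-one | O=C1C=C(COC(=O)c3ccccc3)[C@H](O[Si](C)(C)C(C)(C)C)[C@H]2OC(C)(C)O[C@@H]12
F7 | step 8 | 3-(benzoyloxymethyl)-4-(tert-butyldimethylsilyloxy)-5,6-(isopropylidenedioxy)cyclohex-2-en-1-ol with the hydroxyl on the β face (cis to O6) | O[C@H]1C=C(COC(=O)c3ccccc3)[C@H](O[Si](C)(C)C(C)(C)C)[C@H]2OC(C)(C)O[C@@H]12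
F8 | step 10 | 1-acetoxy-3-(benzoyloxymethyl)-4-(tert-butyldimethylsilyloxy)cyclohex-2-ene-5,6-diol | CC(=O)O[C@@H]1C=C(COC(=O)c3ccccc3)[C@H](O[Si](C)(C)C(C)(C)C)[C@@H](O)[C@H]1O
F9 | step 10 | O6-triethylsilyl ether of F8 | CC(=O)O[C@@H]1C=C(COC(=O)c3ccccc3)[C@H](O[Si](C)(C)C(C)(C)C)[C@@H](O)[C@H]1O[Si](CC)(CC)CC
F10 | step 10 | O5-benzoate of F9 | CC(=O)O[C@@H]1C=C(COC(=O)c3ccccc3)[C@H](O[Si](C)(C)C(C)(C)C)[C@@H](OC(=O)c4ccccc4)[C@H]1O[Si](CC)(CC)CC
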